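**Retrosynthetic overview**
1. Target ⇒ 8‑hydroxy‑6,12‑olide with C14 masked as a diethyl acetal and O15 as a TBS ether (late O8 methacrylation, then one acidic unmasking).
2. Rings are formed in the biosynthetic order: first the ten‑membered carbocycle by C6–C7 bond formation (the bond a germacrene synthase makes from farnesyl diphosphate), here by intramolecular Cr(II) allylation of the C6 enal; then the γ‑lactone by O6→C12 acylation in the same flask.
3. C7 is used as a geminal allyl dianion: methyl 3‑bromo‑2‑(bromomethyl)acrylate first allylates the C8 aldehyde (sets C8, leaves Br on C7), and the same carbon then closes the ring onto C6.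
4. Open chain: B‑alkyl Suzuki union at C3–C4 of a (Z)‑iodoalkene from 2‑butyne‑1,4‑diol (C15/C4/C5/C6) with a diene made by vinylcuprate carbocupration of propiolaldehyde diethyl acetal and acylation with ethyl chlorooxoacetate (C14/C10/C1–C3/C9/C8).
5. Stereochemistry: C9 by asymmetric transfer hydrogenation, C8 by chelation control from C9, C6/C7 in the ring closure; both ring‑cis alkenes are fixed before cyclisation.

Assumption: atom labels C1–C15 are the germacrane positions of the target (SMILES read as 6R,7S,8S,9S; C2 trans to CHO and C6 trans to CH2OH across the two ring alkenes); bromide 7 is used as an E/Z mixture and 21–23 as C7 isomer mixtures, because all converge on the same allylmetal.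

**Step 1**
Reactants: 1 but‑2‑yne‑1,4‑diol
Product: 2 4‑{[tert‑butyl(dimethyl)silyl]oxy}but‑2‑yn‑1‑ol
Conditions: NaH (1.0 equiv), THF, 0 °C; TBSCl (1.0 equiv), 0 °C → rt (diol 3 equiv)
Reagents that add atoms: tert‑butyldimethylsilyl chloride, CC(C)(C)[Si](C)(C)Cl
Why: Monosilylation of the symmetrical diol through its monosodium alkoxide (Williamson‑type O‑silylation) differentiates the future O15 (silylated, kept to the end) from O6 (free) at the outset; no stereocentre is formed.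

**Step 2**
Reactants: 2 4‑{[tert‑butyl(dimethyl)silyl]oxy}but‑2‑yn‑1‑ol
Product: 4 (2Z)‑4‑{[tert‑butyl(dimethyl)silyl]oxy}‑3‑iodobut‑2‑en‑1‑ol, via cyclic alkenylaluminate 3 (not isolated)
Conditions: Red‑Al (1.6 equiv), Et2O, 0 °C → rt; EtOAc; then I2 (2 equiv), THF, −78 → 0 °C; aq. Rochelle salt
Reagents that add atoms: iodine, II
Why: Hydroxyl‑directed trans‑hydroalumination of the propargylic alcohol (Red‑Al reduction) followed by iodinolysis of the cyclic alkenylaluminate with retention gives the (Z)‑3‑iodoallylic alcohol, so iodine (the later C3 attachment point) is cis to C6 and CH2OTBS (C15) is trans to C6.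

**Step 3**
Reactants: 5 methyl 2‑(bromomethyl)prop‑2‑enoate
Product: 7 methyl 3‑bromo‑2‑(bromomethyl)prop‑2‑enoate, via tribromo ester 6 (not isolated)
Conditions: Br2 (1.05 equiv), CH2Cl2, 0 °C → rt; then Et3N (1.0 equiv), 0 °C
Reagents that add atoms: bromine, BrBr
Why: Bromine addition to the acrylate followed by E2 dehydrobromination (loss of the α‑bromine with a β‑hydrogen, the same amine elimination used to make α‑(bromomethyl)acrylates) gives the 3‑bromoacrylate; its alkene geometry is irrelevant because both isomers give the same allylmetal.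

**Step 4**
Reactants: 8 bromoethene; 9 3,3‑diethoxyprop‑1‑yne; 10 ethyl chlorooxoacetate
Product: 14 ethyl (3Z)‑3‑(diethoxymethyl)‑2‑oxohexa‑3,5‑dienoate, via ethenyllithium 11 (not isolated), via lithium diethenylcuprate 12 (not isolated), via dienyl(ethenyl)cuprate 13 (not isolated)
Conditions: 8 (2 equiv), t‑BuLi (4 equiv), Et2O, −78 °C; CuBr·SMe2 (1 equiv), −45 °C; 9 (1 equiv), −45 → −25 °C; 10 (2.5 equiv), −78 → −20 °C
Reagents that add atoms: none
Why: Alexakis–Normant carbocupration of a propargylic acetal in ether is syn and puts copper on the carbon next to the acetal, so the vinyl group (C2) ends cis to copper, and acylation of the alkenylcuprate by the acid chloride with retention fixes the C1=C10 geometry (C2 cis to C9, trans to C14).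

**Step 5**
Reactants: 14 ethyl (3Z)‑3‑(diethoxymethyl)‑2‑oxohexa‑3,5‑dienoate
Product: 15 ethyl (2S,3E)‑3‑(diethoxymethyl)‑2‑hydroxyhexa‑3,5‑dienoate
Conditions: RuCl(TsDPEN)(p‑cymene) (1 mol %, enantiomer giving the S alcohol), HCO2H/Et3N (1:1), CH2Cl2, 0 °C → rt
Reagents that add atoms: none
Why: Noyori asymmetric transfer hydrogenation reduces the α‑keto ester 1,2‑selectively and sets C9 as S, the alkenyl group taking the place of the aryl group in the CH/π‑controlled transition state.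

**Step 6**
Reactants: 15 ethyl (2S,3E)‑3‑(diethoxymethyl)‑2‑hydroxyhexa‑3,5‑dienoate
Product: 16 ethyl (2S,3E)‑3‑(diethoxymethyl)‑2‑methoxyhexa‑3,5‑dienoate
Conditions: Ag2O (3 equiv), MeI (10 equiv), 4 Å MS, Et2O, rt, dark
Reagents that add atoms: iodomethane, CI
Why: Purdie methylation O‑alkylates the α‑hydroxy ester without a strong base, so the C9 centre (α to the ester and allylic) is not epimerised and the C9 methyl ether of the target is in place.

**Step 7**
Reactants: 16 ethyl (2S,3E)‑3‑(diethoxymethyl)‑2‑methoxyhexa‑3,5‑dienoate; 4 (2Z)‑4‑{[tert‑butyl(dimethyl)silyl]oxy}‑3‑iodobut‑2‑en‑1‑ol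
Product: 18 ethyl (2S,3E,7E)‑7‑({[tert‑butyl(dimethyl)silyl]oxy}methyl)‑3‑(diethoxymethyl)‑9‑hydroxy‑2‑methoxynona‑3,7‑dienoate, via B‑alkyl‑9‑BBN adduct 17 (not isolated)
Conditions: 9‑BBN (1.2 equiv), THF, 0 °C → rt; then 4 (1.0 equiv), Pd(dppf)Cl2 (5 mol %), AsPh3 (5 mol %), Cs2CO3 (2 equiv), DMF/H2O, rt
Reagents that add atoms: none
Why: 9‑BBN hydroborates only the terminal vinyl group of the diene (anti‑Markovnikov, boron on C3), and B‑alkyl Suzuki–Miyaura coupling with the alkenyl iodide proceeds with retention under mild base, forming C3–C4 and fixing the C4=C5 geometry (C3 cis to C6).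

**Step 8**
Reactants: 18 ethyl (2S,3E,7E)‑7‑({[tert‑butyl(dimethyl)silyl]oxy}methyl)‑3‑(diethoxymethyl)‑9‑hydroxy‑2‑methoxynona‑3,7‑dienoate
Product: 19 (2S,3E,7E)‑7‑({[tert‑butyl(dimethyl)silyl]oxy}methyl)‑3‑(diethoxymethyl)‑9‑hydroxy‑2‑methoxynona‑3,7‑dienal
Conditions: DIBAL‑H (2.3 equiv), CH2Cl2, −78 °C; MeOH, then aq. Rochelle salt (pH 7), used at once
Reagents that add atoms: none
Why: DIBAL‑H reduction of an α‑alkoxy ester at −78 °C is a reliable ester‑to‑aldehyde reduction (the free C6 hydroxyl only consumes one hydride), and the neutral cold work‑up keeps the α‑methoxy‑β,γ‑unsaturated aldehyde from epimerising at C9.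

**Step 9**
Reactants: 19 (2S,3E,7E)‑7‑({[tert‑butyl(dimethyl)silyl]oxy}methyl)‑3‑(diethoxymethyl)‑9‑hydroxy‑2‑methoxynona‑3,7‑dienal; 7 methyl 3‑bromo‑2‑(bromomethyl)prop‑2‑enoate
Product: 21 methyl (4R,5S,6E,10E)‑3‑bromo‑10‑({[tert‑butyl(dimethyl)silyl]oxy}methyl)‑6‑(diethoxymethyl)‑4,12‑dihydroxy‑5‑methoxy‑2‑methylidenedodeca‑6,10‑dienoate, via allylindium dibromide 20 (not isolated)
Conditions: 7 (3 equiv), In powder (2.5 equiv), THF/H2O (3:1), rt
Reagents that add atoms: none
Why: Proposed new method: indium inserts into the allylic C–Br bond of 7 and the resulting 2‑(methoxycarbonyl)allylindium adds through its γ‑carbon (the CHBr terminus, SE2′) to the aldehyde, so C7 arrives still carrying bromine (its configuration is irrelevant), while In(III) chelation between the aldehyde oxygen and the α‑methoxy group in water (Cram‑chelate model) gives the 8,9‑syn product with the C8 configuration of the target; the closest known reactions are the aqueous indium Barbier 2‑(alkoxycarbonyl)allylation of α‑alkoxy aldehydes and the indium γ‑bromoallylation with 1,3‑dibromopropene as a gem‑allyl dianion synthon.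

**Step 10**
Reactants: 21 methyl (4R,5S,6E,10E)‑3‑bromo‑10‑({[tert‑butyl(dimethyl)silyl]oxy}methyl)‑6‑(diethoxymethyl)‑4,12‑dihydroxy‑5‑methoxy‑2‑methylidenedodeca‑6,10‑dienoate
Product: 22 methyl (4R,5S,6E,10E)‑3‑bromo‑10‑({[tert‑butyl(dimethyl)silyl]oxy}methyl)‑6‑(diethoxymethyl)‑4‑hydroxy‑5‑methoxy‑2‑methylidene‑12‑oxododeca‑6,10‑dienoate
Conditions: MnO2 (20 equiv), CH2Cl2, rt
Reagents that add atoms: none
Why: Activated MnO2 oxidises only the primary allylic C6 alcohol (the C8 hydroxyl is not allylic), under neutral conditions that leave the allylic bromide, the acetal and the C4=C5 geometry untouched.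

**Step 11**
Reactants: 22 methyl (4R,5S,6E,10E)‑3‑bromo‑10‑({[tert‑butyl(dimethyl)silyl]oxy}methyl)‑6‑(diethoxymethyl)‑4‑hydroxy‑5‑methoxy‑2‑methylidene‑12‑oxododeca‑6,10‑dienoate
Product: 25 (3aR,4S,5S,6E,10E,11aR)‑10‑({[tert‑butyl(dimethyl)silyl]oxy}methyl)‑6‑(diethoxymethyl)‑4‑hydroxy‑5‑methoxy‑3‑methylidene‑3a,4,5,8,9,11a‑hexahydrocyclodeca[b]furan‑2(3H)‑one, via allylchromium(III) dichloride 23 (not isolated), via chromium(III) alkoxide 24 (not isolated)
Conditions: CrCl2 (10 equiv), degassed THF, rt, syringe‑pump addition to 2 mM final concentration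
Reagents that add atoms: none
Why: Intramolecular Nozaki–Hiyama (Cr(II)) allylation: the allylchromium adds through C7 to the C6 enal in a chair transition state in which the ring tether holds C5 and C8 antiperiplanar (H6/H7 trans, as in Cr‑mediated closures of other germacranolide precursors) and allylic strain keeps H8 in the alkene plane so that C6 bonds anti to C9 with the C8 hydroxyl outside (7,8‑anti), after which the chromium alkoxide on O6, the only metal alkoxide present, acylates itself on the ester to give the trans‑fused 6,12‑lactone while the neutral C8–OH stays free.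

**Step 12**
Reactants: 25 (3aR,4S,5S,6E,10E,11aR)‑10‑({[tert‑butyl(dimethyl)silyl]oxy}methyl)‑6‑(diethoxymethyl)‑4‑hydroxy‑5‑methoxy‑3‑methylidene‑3a,4,5,8,9,11a‑hexahydrocyclodeca[b]furan‑2(3H)‑one
Product: 26 (3aS,4S,5S,6E,10E,11aR)‑10‑({[tert‑butyl(dimethyl)silyl]oxy}methyl)‑6‑(diethoxymethyl)‑5‑methoxy‑3‑methylidene‑2‑oxo‑2,3,3a,4,5,8,9,11a‑octahydrocyclodeca[b]furan‑4‑yl 2‑methylprop‑2‑enoate
Conditions: methacrylic anhydride (3 equiv), Et3N (4 equiv), DMAP (0.2 equiv), CH2Cl2, 0 °C → rt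
Reagents that add atoms: methacrylic anhydride, C=C(C)C(=O)OC(=O)C(C)=C
Why: DMAP‑catalysed acylation esterifies the only free hydroxyl (C8) with retention of configuration; O15 is silylated and C14 is an acetal, so no other site competes.

**Step 13**
Reactants: 26 (3aS,4S,5S,6E,10E,11aR)‑10‑({[tert‑butyl(dimethyl)silyl]oxy}methyl)‑6‑(diethoxymethyl)‑5‑methoxy‑3‑methylidene‑2‑oxo‑2,3,3a,4,5,8,9,11a‑octahydrocyclodeca[b]furan‑4‑yl 2‑methylprop‑2‑enoate
Product: 27 (3aS,4S,5S,6E,10E,11aR)‑6‑formyl‑10‑(hydroxymethyl)‑5‑methoxy‑3‑methylidene‑2‑oxo‑2,3,3a,4,5,8,9,11a‑octahydrocyclodeca[b]furan‑4‑yl 2‑methylprop‑2‑enoate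
Conditions: aq. HF (48 %)/MeCN (1:19), 0 °C → rt
Reagents that add atoms: water, O
Why: Aqueous HF cleaves the primary TBS ether and hydrolyses the α,β‑unsaturated diethyl acetal in one operation; the enal released has the thermodynamically preferred geometry (C2 trans to CHO), and the lactone, methacrylate and methyl ether are stable to these conditions.

**Compound list**
1 | but‑2‑yne‑1,4‑diol | OCC#CCO | starting material
2 | 4‑{[tert‑butyl(dimethyl)silyl]oxy}but‑2‑yn‑1‑ol | OCC#CCO[Si](C)(C)C(C)(C)C | intermediate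
3 | sodium cyclic alkenylaluminate from 2 (Al bonded to O6 and C4 in a five‑membered ring, two 2‑methoxyethoxy ligands) | [Na+].COCCO[Al-]1(OCCOC)OCC=C1CO[Si](C)(C)C(C)(C)C | intermediate
4 | (2Z)‑4‑{[tert‑butyl(dimethyl)silyl]oxy}‑3‑iodobut‑2‑en‑1‑ol (I cis to CH2OH) | OC/C=C(\I)CO[Si](C)(C)C(C)(C)C | intermediate
5 | methyl 2‑(bromomethyl)prop‑2‑enoate | C=C(CBr)C(=O)OC | starting material
6 | methyl 2,3‑dibromo‑2‑(bromomethyl)propanoate | BrCC(Br)(CBr)C(=O)OC | intermediate
7 | methyl 3‑bromo‑2‑(bromomethyl)prop‑2‑enoate (E/Z mixture) | BrC=C(CBr)C(=O)OC | intermediate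
8 | bromoethene | C=CBr | starting material
9 | 3,3‑diethoxyprop‑1‑yne | C#CC(OCC)OCC | starting material
10 | ethyl chlorooxoacetate | CCOC(=O)C(Cl)=O | starting material
11 | ethenyllithium | [Li]C=C | intermediate
12 | lithium diethenylcuprate | [Li+].C=C[Cu-]C=C | intermediate
13 | lithium [(1Z)‑1‑(diethoxymethyl)buta‑1,3‑dien‑1‑yl](ethenyl)cuprate (Cu cis to the vinyl group) | [Li+].C=C[Cu-]/C(C(OCC)OCC)=C\C=C | intermediate
14 | ethyl (3Z)‑3‑(diethoxymethyl)‑2‑oxohexa‑3,5‑dienoate | CCOC(=O)C(=O)/C(C(OCC)OCC)=C\C=C | intermediate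
15 | ethyl (2S,3E)‑3‑(diethoxymethyl)‑2‑hydroxyhexa‑3,5‑dienoate | CCOC(=O)[C@@H](O)/C(C(OCC)OCC)=C\C=C | intermediate
16 | ethyl (2S,3E)‑3‑(diethoxymethyl)‑2‑methoxyhexa‑3,5‑dienoate | CCOC(=O)[C@@H](OC)/C(C(OCC)OCC)=C\C=C | intermediate
17 | ethyl (2S,3E)‑6‑(9‑borabicyclo[3.3.1]nonan‑9‑yl)‑3‑(diethoxymethyl)‑2‑methoxyhex‑3‑enoate | CCOC(=O)[C@@H](OC)/C(C(OCC)OCC)=C\CCB1C2CCCC1CCC2 | intermediate
18 | ethyl (2S,3E,7E)‑7‑({[tert‑butyl(dimethyl)silyl]oxy}methyl)‑3‑(diethoxymethyl)‑9‑hydroxy‑2‑methoxynona‑3,7‑dienoate | CCOC(=O)[C@@H](OC)/C(C(OCC)OCC)=C\CC/C(CO[Si](C)(C)C(C)(C)C)=C\CO | intermediate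
19 | (2S,3E,7E)‑7‑({[tert‑butyl(dimethyl)silyl]oxy}methyl)‑3‑(diethoxymethyl)‑9‑hydroxy‑2‑methoxynona‑3,7‑dienal | O=C[C@@H](OC)/C(C(OCC)OCC)=C\CC/C(CO[Si](C)(C)C(C)(C)C)=C\CO | intermediate
20 | dibromo[3‑bromo‑2‑(methoxycarbonyl)prop‑2‑en‑1‑yl]indium | COC(=O)C(C[In](Br)Br)=CBr | intermediate
21 | methyl (4R,5S,6E,10E)‑3‑bromo‑10‑({[tert‑butyl(dimethyl)silyl]oxy}methyl)‑6‑(diethoxymethyl)‑4,12‑dihydroxy‑5‑methoxy‑2‑methylidenedodeca‑6,10‑dienoate (C3 epimers; C3 = C7 of the target) | COC(=O)C(=C)C(Br)[C@H](O)[C@@H](OC)/C(C(OCC)OCC)=C\CC/C(CO[Si](C)(C)C(C)(C)C)=C\CO | intermediate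
22 | methyl (4R,5S,6E,10E)‑3‑bromo‑10‑({[tert‑butyl(dimethyl)silyl]oxy}methyl)‑6‑(diethoxymethyl)‑4‑hydroxy‑5‑methoxy‑2‑methylidene‑12‑oxododeca‑6,10‑dienoate (C3 epimers) | COC(=O)C(=C)C(Br)[C@H](O)[C@@H](OC)/C(C(OCC)OCC)=C\CC/C(CO[Si](C)(C)C(C)(C)C)=C\C=O | intermediate
23 | allylchromium(III) dichloride from 22 (Cr on C13H2, C7=C11 double bond, geometry not fixed) | COC(=O)C(C[Cr](Cl)Cl)=C[C@H](O)[C@@H](OC)/C(C(OCC)OCC)=C\CC/C(CO[Si](C)(C)C(C)(C)C)=C\C=O | intermediate
24 | chromium(III) alkoxide of the ring‑closed hydroxy ester (ten‑membered ring formed, O6–Cr, lactone not yet closed) | O[C@H]1[C@@H](C(=C)C(=O)OC)[C@H](O[Cr](Cl)Cl)/C=C(/CO[Si](C)(C)C(C)(C)C)CC/C=C(/C(OCC)OCC)[C@@H]1OC | intermediate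
25 | (3aR,4S,5S,6E,10E,11aR)‑10‑({[tert‑butyl(dimethyl)silyl]oxy}methyl)‑6‑(diethoxymethyl)‑4‑hydroxy‑5‑methoxy‑3‑methylidene‑3a,4,5,8,9,11a‑hexahydrocyclodeca[b]furan‑2(3H)‑one | O[C@H]1[C@H]2C(=C)C(=O)O[C@@H]2/C=C(/CO[Si](C)(C)C(C)(C)C)CC/C=C(/C(OCC)OCC)[C@@H]1OC | intermediate
26 | (3aS,4S,5S,6E,10E,11aR)‑10‑({[tert‑butyl(dimethyl)silyl]oxy}methyl)‑6‑(diethoxymethyl)‑5‑methoxy‑3‑methylidene‑2‑oxo‑2,3,3a,4,5,8,9,11a‑octahydrocyclodeca[b]furan‑4‑yl 2‑methylprop‑2‑enoate | C=C(C)C(=O)O[C@H]1[C@H]2C(=C)C(=O)O[C@@H]2/C=C(/CO[Si](C)(C)C(C)(C)C)CC/C=C(/C(OCC)OCC)[C@@H]1OC | intermediate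
27 | (3aS,4S,5S,6E,10E,11aR)‑6‑formyl‑10‑(hydroxymethyl)‑5‑methoxy‑3‑methylidene‑2‑oxo‑2,3,3a,4,5,8,9,11a‑octahydrocyclodeca[b]furan‑4‑yl 2‑methylprop‑2‑enoate (CNP0114830.1) | C=C(C)C(=O)O[C@H]1[C@H]2C(=C)C(=O)O[C@@H]2/C=C(/CO)CC/C=C(/C=O)[C@@H]1OC | target

**Step count**
Total: 13 steps. Longest linear sequence: 10 steps (steps 4–13, from bromoethene, 3,3‑diethoxyprop‑1‑yne and ethyl chlorooxoacetate); steps 1–2 and step 3 are side branches.

**Three steps most likely to fail**

Step 11 (ring closure). The allylchromium could lose the C8 oxygen by elimination, the C8 hydroxyl could capture the ester to give the 8,12‑lactone, or the wrong C6/C7 diastereomer could form. The fallback sets out from 21 and blocks O8 before the ring is closed. Both hydroxyls are silylated (TESOTf, 2,6‑lutidine, CH2Cl2, −78 °C) to give the bis(triethylsilyl) ether of 21 F3. Swern oxidation with i‑Pr2NEt then cleaves and oxidises only the primary allylic TES ether, giving the 8‑O‑triethylsilyl enal F4. CrCl2 closure under high dilution gives the 8‑O‑triethylsilyl macrolactone F5, in which only O6 can lactonise. PPTS in ethanol at 0 °C removes the secondary TES group while the TBS ether and the diethyl acetal stay, and the route is rejoined at 25.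

Step 9 (first allylation with 7). The allylindium might react at its CH2 terminus, the product bromide might be reduced further, or the acetal might suffer in the aqueous medium. The fallback sets out from 7 and 19 and replaces the in‑situ Barbier reagent by an isolable allylstannane. Bromide 7 is stannylated at its allylic C–Br bond (hexabutylditin, Pd2(dba)3 cat., THF) to give methyl 3‑bromo‑2‑[(tributylstannyl)methyl]prop‑2‑enoate F2. F2 is added to 19 with MgBr2·OEt2 in CH2Cl2 at −20 °C (chelation‑controlled SE2′ allylstannane addition, anhydrous), and the route is rejoined at 21.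

Step 4 (three‑component carbocupration/acylation). The α‑acetal alkenylcuprate may acylate sluggishly or eliminate ethoxide, and 14 is a cis‑dienone that can equilibrate with its 2H‑pyran valence isomer. The fallback sets out from 8 and 9. Cuprate 13 is made as before but quenched with iodine to give the isolable (2Z)‑1,1‑diethoxy‑2‑iodopenta‑2,4‑diene F1. F1 is converted into the alkenyllithium (t‑BuLi, 2 equiv, Et2O, −78 °C) and added inversely to diethyl oxalate (3 equiv, −78 °C), and the keto ester is carried cold into step 5; the route is rejoined at 14.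

**Further compounds**
F1 | step 4 | (2Z)‑1,1‑diethoxy‑2‑iodopenta‑2,4‑diene | I/C(C(OCC)OCC)=C\C=C
F2 | step 9 | methyl 3‑bromo‑2‑[(tributylstannyl)methyl]prop‑2‑enoate | CCCC[Sn](CCCC)(CCCC)CC(=CBr)C(=O)OC
F3 | step 11 | methyl (4R,5S,6E,10E)‑3‑bromo‑10‑({[tert‑butyl(dimethyl)silyl]oxy}methyl)‑6‑(diethoxymethyl)‑5‑methoxy‑2‑methylidene‑4,12‑bis[(triethylsilyl)oxy]dodeca‑6,10‑dienoate | COC(=O)C(=C)C(Br)[C@H](O[Si](CC)(CC)CC)[C@@H](OC)/C(C(OCC)OCC)=C\CC/C(CO[Si](C)(C)C(C)(C)C)=C\CO[Si](CC)(CC)CC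
F4 | step 11 | methyl (4R,5S,6E,10E)‑3‑bromo‑10‑({[tert‑butyl(dimethyl)silyl]oxy}methyl)‑6‑(diethoxymethyl)‑5‑methoxy‑2‑methylidene‑12‑oxo‑4‑[(triethylsilyl)oxy]dodeca‑6,10‑dienoate | COC(=O)C(=C)C(Br)[C@H](O[Si](CC)(CC)CC)[C@@H](OC)/C(C(OCC)OCC)=C\CC/C(CO[Si](C)(C)C(C)(C)C)=C\C=O
F5 | step 11 | (3aS,4S,5S,6E,10E,11aR)‑10‑({[tert‑butyl(dimethyl)silyl]oxy}methyl)‑6‑(diethoxymethyl)‑5‑methoxy‑3‑methylidene‑4‑[(triethylsilyl)oxy]‑3a,4,5,8,9,11a‑hexahydrocyclodeca[b]furan‑2(3H)‑one | CC[Si](CC)(CC)O[C@H]1[C@H]2C(=C)C(=O)O[C@@H]2/C=C(/CO[Si](C)(C)C(C)(C)C)CC/C=C(/C(OCC)OCC)[C@@H]1OC
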